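## The problem

Mollicellin B (18) is a depsidone. Ring A, an orsellinate-type benzene, carries CH3, H, OH, CHO, an ether oxygen and a carboxyl carbon on six consecutive carbons. It is joined to the pentasubstituted ring B by a diaryl ether and by an aryl ester, and these two links close the seven-membered ring C. Ring B also carries ring D, a 2,2-dimethylpyran-4-one whose ketone carbon sits next to the ring B methyl group and whose ring oxygen is para to the ester oxygen. The molecule has no stereocentre, so the whole task is regiochemical: ten of the twelve arene positions are substituted, and the three oxygens of ring B must end in three different functions (lactone, ether, pyranone). The hardest single bond is the ether at ring A, whose carbon lies between the formyl-bearing and the carboxyl-bearing carbons. Late steps are limited by the salicylaldehyde unit, by the aryl ester of ring C (opened by nucleophiles and alkoxides) and by the enolisable chromanone; hydrogenolysis is excluded once the aldehyde is present. The enabling feature is the order of the ring A carbons. The CH3-, H-, OH- and CHO-bearing carbons correspond to C6, C5, C4 and C3 of 4-methoxy-6-methyl-2-pyranone, and the two remaining, adjacent carbons carry an oxygen donor and an acyl acceptor, so they are the two carbons of a polarised aryloxy-ynoate.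

## Retrosynthesis

**Ring C, ester bond (18 ⇒ 17).** The bond between the ring A acyl carbon and the ring B oxygen is cut last. The alternative, closing the ether last, would need substitution at the doubly ortho-substituted ring A carbon on a substrate that already holds a lactone and an aldehyde. In hydroxy acid 17 the ether holds acid and phenol together, so a carbodiimide closure only has to prefer the ring B hydroxyl over the ring A hydroxyl, which is para to the carboxyl and hydrogen-bonded to the aldehyde.

**Functional-group level (17 ⇒ 16 ⇒ 15).** Acid 17 is the fully deprotected form of 16, whose isopropyl ether, benzyl ester and aldehyde-chelated methyl ether all fall to one Lewis acid. The formyl group of 16 is traced to the bromine of 15. A bromine survives the thermal step, marks the position without ambiguity and is exchanged for CHO by palladium-catalysed carbonylation.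

**Ring A (15 ⇒ 11 + 13, through 14).** Two ring A bonds are cut: bromine-bearing carbon to ether carbon, and methyl-bearing carbon to carboxyl-bearing carbon. Compared with the classical cut at the ether C–O bond, this makes the crowded ether carbon during ring construction, and it divides 15 into two halves of similar size, ynoate 11 and bromopyranone 13. The forward reaction must be a regioselective [4+2] addition to bicycle 14, which loses CO2 and needs no separate oxidation.

**Diene (13 ⇒ 12).** The C–Br bond is cut. Pyranone 12 is commercial (or one methylation away from triacetic acid lactone), and C3, between carbonyl and methoxy, is its only enol-ether-activated position.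

**Alkyne (11 ⇒ 10 ⇒ 7 + 9; 9 ⇒ 8).** The triple bond of 11 is traced to loss of HCl from chloroenoate 10, and the aryl O–C(sp2) bond of 10 to vinylic substitution of phenol 7 on dichloroacrylate 9, the benzyl ester of acid 8. The usual acetylide route to ynol ethers needs n-butyllithium, which the chromanone ketone would not survive. This route asks only for clean mono-substitution and a controlled elimination.

**Oxygen differentiation on ring B (7 ⇒ 6 ⇒ 5).** Phenol 7 has the future ester oxygen masked and the future ether oxygen free, which is the reverse of what the starting phenol supplies. Isopropylation of 5 to 6 followed by chloride demethylation makes the swap. The methyl ether is para to the ketone and so activated, while the isopropyl group resists SN2 attack and is later cleaved by BCl3.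

**Ring D and the third oxygen (5 ⇒ 3 + 4; 3 ⇒ 2 ⇒ 1).** Ring D is cut at the aryl–acyl bond and the aryl O–CMe2 bond, giving hydroquinone 3 and acid 4. Only one hydroxyl of 3 has free ortho positions, so the ring oxygen is fixed. The acyl position is the one regiochemical question left, and it is placed at the first C–C bond-forming step on cheap material. Hydroquinone 3 comes from phenol 1 by para-oxygenation through quinone 2.

## Roads not taken

**Alternative 1: oxidative para-lactonisation.** The cut is the bond between the ester oxygen and ring B. Precursor A1 is a diaryl ether acid whose ring B is a 3-hydroxy-5-methylphenyl group. PhI(OAc)2 in (CF3)2CHOH, or an anode, would oxidise that phenol; the carboxyl group would add at the carbon para to the hydroxyl, and loss of a proton would give depsidone A2.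
- Merits: ring B needs only two oxygens, no oxygen differentiation is required, and ring C closes without activating the acid. On the ring B side this road is shorter than the chosen one.
- Weak points: the attacked carbon lies between a methyl and an aryloxy group, so ortho attack and quinone formation compete. The aldehyde and the electron-rich ring A are exposed to trivalent iodine. The ether of A1 still has to be made at the doubly ortho-substituted ring A carbon. Ring D must then be annulated onto A2 with 4 in strong acid, next to a lactone and an aldehyde, with the same positional question as in step 2 but at the end.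
- Comparison: the chosen plan settles ring D in its second step and never has to substitute at the hindered ring A carbon; it pays with three extra steps on ring B.

**Alternative 2: Moore rearrangement.** The cut runs through ring B, between the carbon that will carry the ring D oxygen and the carbon that will carry the ketone. Cyclobutenone A3, bound through its enol-ether oxygen to ring A, would open on heating to a dienylketene and close by a six-electron electrocyclisation to hydroquinone A4.
- Merits: the key step is thermal, neutral and well established for this substrate class. Its precedent is better than that of the chosen cycloaddition.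
- Weak points: a hindered, hydrogen-bonded ring A phenol must first be attached to the four-membered ring. After the key step A4 still lacks ring D, and the annulation with 4 must be run in strong acid beside a tert-butyl ester and a dioxolane, choosing one of two free hydroxyls and one of two ortho positions. Ester cleavage, lactonisation and unmasking follow.
- Comparison: the chosen plan sets the more reliable key step against a shorter and more convergent end (three steps after the key step, ring D in place before the halves meet).

**Alternative 3: tethered Danheiser benzannulation.** Four ring A bonds are cut and ring C closes in the same event. Irradiation of diazo ketoester A5 would give, by Wolff rearrangement, an acyl(isopropenyl)ketene. This would add to the ynol ether held on the neighbouring catechol oxygen, and four-electron opening and six-electron closure would give A6, the target with its formyl group as a silylated hydroxymethyl group.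
- Merits: two rings in one operation, ester and ether oxygens already in place, no lactonisation, a free ring A phenol, and only desilylation and oxidation afterwards. If it worked it would be shorter than the chosen end game.
- Weak points: A5 combines a diazo group beside an isopropenyl ketone (prone to intramolecular dipolar cycloaddition), an aryl ester and an ynol ether. The ynol ether has no ester to allow a lithium-free synthesis, so it conflicts with the chromanone. The ketene–alkyne addition must pass through a strained fused bicycle, the aryl ketone of ring D absorbs in the photolysis window, and the catechol must be differentiated just as in the chosen plan.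
- Comparison: the chosen plan offers two robust, separately made partners, a purely thermal key step and an alkyne that can be made under mild conditions.

Key step: step 9

Remark: 18 has no stereocentre; the only chiral species is the transient racemic bicycle 14. Compound 10 is drawn as its Z isomer, and the E isomer would serve equally in step 7.

## Route

Step 1
Reactants: 1 2-methoxy-6-methylphenol
Product: 3 2-methoxy-6-methylbenzene-1,4-diol, via 2-methoxy-6-methyl-1,4-benzoquinone 2 (not isolated)
Conditions: Co(salen) (5 mol %), O2 (1 atm), DMF, rt; then EtOAc, aq. Na2S2O4, rt
Reagents that add atoms: dioxygen, O=O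
Why: Oxygenation of a phenol catalysed by the salen complex of divalent cobalt gives the para-quinone because both ortho positions are blocked; dithionite in the work-up reduces 2 to the hydroquinone, which is used at once to avoid re-oxidation.

Step 2
Reactants: 3 2-methoxy-6-methylbenzene-1,4-diol; 4 3-methylbut-2-enoic acid
Product: 5 6-hydroxy-7-methoxy-2,2,5-trimethylchroman-4-one
Conditions: MeSO3H/P2O5 (Eaton's reagent), 70 °C
Reagents that add atoms: none
Why: Friedel–Crafts acylation followed by 6-endo-trig oxa-Michael closure (chromanone annulation of a phenol with a β,β-dimethylacrylic acid). Only the 4-hydroxyl has free ortho positions, and the one next to the methyl group is para to the methoxy group, the site electrophiles take in orcinol-type arenes in preference to the position between two oxygens.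

Step 3
Reactants: 5 6-hydroxy-7-methoxy-2,2,5-trimethylchroman-4-one
Product: 6 6-isopropoxy-7-methoxy-2,2,5-trimethylchroman-4-one
Conditions: 2-bromopropane, K2CO3, DMF, 70 °C
Reagents that add atoms: 2-bromopropane, CC(C)Br
Why: Williamson etherification of the only phenol; the secondary alkyl group is chosen because it resists the nucleophilic dealkylation of step 4 and is cleaved by BCl3 at the end.

Step 4
Reactants: 6 6-isopropoxy-7-methoxy-2,2,5-trimethylchroman-4-one
Product: 7 7-hydroxy-6-isopropoxy-2,2,5-trimethylchroman-4-one
Conditions: LiCl, DMF, 150 °C; then aq. HCl
Reagents that add atoms: none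
Why: Nucleophilic demethylation (SN2 at methyl by chloride); the 7-oxygen is para to the ketone, so its phenoxide is a good leaving group, while the isopropyl ether is inert to SN2 attack.

Step 5
Reactants: 8 3,3-dichloroacrylic acid
Product: 9 benzyl 3,3-dichloroacrylate
Conditions: BnBr, K2CO3, DMF, rt
Reagents that add atoms: benzyl bromide, BrCc1ccccc1
Why: O-Alkylation of the carboxylate; the benzyl ester tolerates the amide base at −78 °C and the thermal step, and is cleaved by BCl3 at the end.

Step 6
Reactants: 7 7-hydroxy-6-isopropoxy-2,2,5-trimethylchroman-4-one; 9 benzyl 3,3-dichloroacrylate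
Product: 10 benzyl (Z)-3-chloro-3-[(6-isopropoxy-2,2,5-trimethyl-4-oxochroman-7-yl)oxy]acrylate
Conditions: 9 (1.3 equiv), K2CO3, DMF, rt to 40 °C
Reagents that add atoms: none
Why: Nucleophilic vinylic substitution by addition–elimination at the β-carbon of a β,β-dihaloacrylate; the aryloxy group that has entered lowers the electrophilicity of 10, so a second substitution should be slow, and the isopropyl ether prevents the neighbouring oxygen from closing a dioxole.

Step 7
Reactants: 10 benzyl (Z)-3-chloro-3-[(6-isopropoxy-2,2,5-trimethyl-4-oxochroman-7-yl)oxy]acrylate
Product: 11 benzyl 3-[(6-isopropoxy-2,2,5-trimethyl-4-oxochroman-7-yl)oxy]propiolate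
Conditions: LiN(i-Pr)2 (2.2 equiv), THF, −78 °C; AcOH, −78 °C
Reagents that add atoms: none
Why: Dehydrochlorination of a 1-haloenol ether to an alkynyl ether through the ester-stabilised α-vinyl anion (E1cB), the same reaction type that gives ynoates from β-halo- or β-sulfonyloxy-acrylates. Chloride is by far the better of the two possible leaving groups, and the first equivalent of base stores the chromanone as its enolate until the acidic quench.

Step 8
Reactants: 12 4-methoxy-6-methyl-2H-pyran-2-one
Product: 13 3-bromo-4-methoxy-6-methyl-2H-pyran-2-one
Conditions: NBS, MeCN, rt
Reagents that add atoms: N-bromosuccinimide, O=C1CCC(=O)N1Br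
Why: Electrophilic bromination at C3, the enol-ether carbon between the lactone carbonyl and the methoxy group, which is the known site of halogenation of 4-alkoxy-2-pyranones.

Step 9
Reactants: 11 benzyl 3-[(6-isopropoxy-2,2,5-trimethyl-4-oxochroman-7-yl)oxy]propiolate; 13 3-bromo-4-methoxy-6-methyl-2H-pyran-2-one
Product: 15 benzyl 3-bromo-2-[(6-isopropoxy-2,2,5-trimethyl-4-oxochroman-7-yl)oxy]-4-methoxy-6-methylbenzoate, via bridged bicyclic lactone 14 (not isolated)
Conditions: 13 (3 equiv), BHT (cat.), o-dichlorobenzene, 170 °C, sealed tube
Reagents that add atoms: none
Why: Proposed new method: the [4+2] cycloaddition of a 2-pyranone with an alkyne followed by extrusion of CO2 is a known benzene synthesis, but a 3-aryloxypropiolate has not been used as the 2π partner; the closest known cases are the thermal reactions of 4-methoxy-6-methyl-2-pyranone with propiolates and acetylenedicarboxylates and of 3-bromo-2-pyranones with acrylates. Pyranone 13 reacts as a diene across C3 and C6, the alkyne adds suprafacially to give the 2-oxabicyclo[2.2.2]octadienone 14, and a retro-[4+2] loss of CO2 gives the benzene directly with no oxidation step. Ring A thus closes by an intermolecular, thermally allowed [4+2] cycloaddition that forms both new C–C bonds in one event (C3 to the aryloxy-bearing alkyne carbon, C6 to the ester-bearing alkyne carbon); no other ring is closed. The two bridgehead stereocentres of 14 are fixed relative to each other by the bicyclic frame, arise as a racemate and vanish on aromatisation, so no stereocontrol is needed. The selectivity required is orientation: the 4-methoxy group and the ring oxygen make C3 the nucleophilic and C6 the electrophilic terminus of 13, while in 11 the aryloxy-bearing carbon is the electrophilic β-carbon of the ynoate and the ester-bearing carbon is the nucleophilic carbon of the ynol ether, so both frontier-orbital pairings join C3 to C–OAr and C6 to C–CO2Bn. The bromine lowers the LUMO of the diene and makes it ambiphilic, which should offset the reduced electrophilicity of the push–pull alkyne, and it fixes the future formyl position. An alkyne has no substituent out of the bonding plane, which is why two fully substituted diene termini can still be joined, and the excess of the cheap pyranone drives the bimolecular step.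

Step 10
Reactants: 15 benzyl 3-bromo-2-[(6-isopropoxy-2,2,5-trimethyl-4-oxochroman-7-yl)oxy]-4-methoxy-6-methylbenzoate
Product: 16 benzyl 3-formyl-2-[(6-isopropoxy-2,2,5-trimethyl-4-oxochroman-7-yl)oxy]-4-methoxy-6-methylbenzoate
Conditions: Pd(OAc)2 (3 mol %), di(1-adamantyl)-n-butylphosphine (9 mol %), TMEDA, CO/H2 (1:1, 5 bar), toluene, 100 °C
Reagents that add atoms: carbon monoxide, [C-]#[O+]
Why: Palladium-catalysed reductive carbonylation of an aryl bromide (oxidative addition to zerovalent palladium, CO insertion, hydrogenolysis of the acyl complex). The bulky electron-rich phosphine is what allows oxidative addition into a bromide flanked by two oxygen substituents, and the homogeneous catalyst under CO leaves the benzyl ester, ketone and ethers untouched.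

Step 11
Reactants: 16 benzyl 3-formyl-2-[(6-isopropoxy-2,2,5-trimethyl-4-oxochroman-7-yl)oxy]-4-methoxy-6-methylbenzoate
Product: 17 3-formyl-4-hydroxy-2-[(6-hydroxy-2,2,5-trimethyl-4-oxochroman-7-yl)oxy]-6-methylbenzoic acid
Conditions: BCl3, CH2Cl2, −78 °C to rt; then H2O
Reagents that add atoms: none
Why: Lewis-acid dealkylation with BCl3: the isopropyl ether and the benzyl ester cleave through stabilised alkyl cations captured by chloride, and the methyl ether is cleaved because the ortho-formyl group chelates boron. The diaryl ether and the ring D oxygen, which is deactivated by conjugation with the ketone, should stay intact.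

Step 12
Reactants: 17 3-formyl-4-hydroxy-2-[(6-hydroxy-2,2,5-trimethyl-4-oxochroman-7-yl)oxy]-6-methylbenzoic acid
Product: 18 mollicellin B
Conditions: DCC, DMAP (cat.), CH2Cl2/THF, high dilution, 0 °C to rt
Reagents that add atoms: none
Why: Carbodiimide (Steglich-type) lactonisation, a 7-exo-trig attack of the ring B hydroxyl on the O-acylisourea, which is the established closure of depsidones from 2-(2-hydroxyaryloxy)benzoic acids. The ether hinge holds this hydroxyl next to the acyl carbon, whereas the ring A hydroxyl is para to the carboxyl and hydrogen-bonded to the aldehyde.

## Compound list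

1 | 2-methoxy-6-methylphenol | COc1cccc(C)c1O | starting material
2 | 2-methoxy-6-methyl-1,4-benzoquinone | COC1=CC(=O)C=C(C)C1=O | intermediate (not isolated)
3 | 2-methoxy-6-methylbenzene-1,4-diol | COc1cc(O)cc(C)c1O | intermediate
4 | 3-methylbut-2-enoic acid | CC(C)=CC(=O)O | starting material
5 | 6-hydroxy-7-methoxy-2,2,5-trimethylchroman-4-one | COc1cc2OC(C)(C)CC(=O)c2c(C)c1O | intermediate
6 | 6-isopropoxy-7-methoxy-2,2,5-trimethylchroman-4-one | COc1cc2OC(C)(C)CC(=O)c2c(C)c1OC(C)C | intermediate
7 | 7-hydroxy-6-isopropoxy-2,2,5-trimethylchroman-4-one | CC(C)Oc1c(O)cc2OC(C)(C)CC(=O)c2c1C | intermediate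
8 | 3,3-dichloroacrylic acid | OC(=O)C=C(Cl)Cl | starting material
9 | benzyl 3,3-dichloroacrylate | O=C(OCc1ccccc1)C=C(Cl)Cl | intermediate
10 | benzyl (Z)-3-chloro-3-[(6-isopropoxy-2,2,5-trimethyl-4-oxochroman-7-yl)oxy]acrylate | O=C(OCc1ccccc1)/C=C(\Cl)Oc1cc2OC(C)(C)CC(=O)c2c(C)c1OC(C)C | intermediate
11 | benzyl 3-[(6-isopropoxy-2,2,5-trimethyl-4-oxochroman-7-yl)oxy]propiolate | O=C(OCc1ccccc1)C#COc1cc2OC(C)(C)CC(=O)c2c(C)c1OC(C)C | intermediate
12 | 4-methoxy-6-methyl-2H-pyran-2-one | COC1=CC(=O)OC(C)=C1 | starting material
13 | 3-bromo-4-methoxy-6-methyl-2H-pyran-2-one | COC1=C(Br)C(=O)OC(C)=C1 | intermediate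
14 | benzyl 4-bromo-5-methoxy-1-methyl-3-oxo-8-[(6-isopropoxy-2,2,5-trimethyl-4-oxochroman-7-yl)oxy]-2-oxabicyclo[2.2.2]octa-5,7-diene-7-carboxylate (racemic; one enantiomer drawn) | O=C1O[C@]2(C)C=C(OC)[C@@]1(Br)C(Oc1cc3OC(C)(C)CC(=O)c3c(C)c1OC(C)C)=C2C(=O)OCc1ccccc1 | intermediate (not isolated)
15 | benzyl 3-bromo-2-[(6-isopropoxy-2,2,5-trimethyl-4-oxochroman-7-yl)oxy]-4-methoxy-6-methylbenzoate | O=C(OCc1ccccc1)c1c(C)cc(OC)c(Br)c1Oc1cc2OC(C)(C)CC(=O)c2c(C)c1OC(C)C | intermediate
16 | benzyl 3-formyl-2-[(6-isopropoxy-2,2,5-trimethyl-4-oxochroman-7-yl)oxy]-4-methoxy-6-methylbenzoate | O=Cc1c(OC)cc(C)c(C(=O)OCc2ccccc2)c1Oc1cc2OC(C)(C)CC(=O)c2c(C)c1OC(C)C | intermediate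
17 | 3-formyl-4-hydroxy-2-[(6-hydroxy-2,2,5-trimethyl-4-oxochroman-7-yl)oxy]-6-methylbenzoic acid | O=Cc1c(O)cc(C)c(C(=O)O)c1Oc1cc2OC(C)(C)CC(=O)c2c(C)c1O | intermediate
18 | mollicellin B | Cc1cc(O)c(C=O)c2c1C(=O)Oc1c(cc3c(c1C)C(=O)CC(C)(C)O3)O2 | target

## Step count and least certain steps

Total steps: 12. Longest linear sequence: 10 (steps 1, 2, 3, 4, 6, 7, 9, 10, 11, 12).

**Step 9 (key step, Proposed new method).** The most likely failure is a cycloaddition too slow to compete with thermal degradation or hydration of the ynol ether: the aryloxy donor raises the LUMO of the alkyne and both diene termini are fully substituted. Addition in the reverse orientation is the second concern. The fallback uses known chemistry and forms the ether by nucleophilic aromatic substitution. It sets out from phenol 7 and comes back at aldehyde 16, so steps 5 to 10 are bypassed. Phenol 7 (K2CO3, DMF, 60–80 °C) would displace fluoride from benzyl 2-fluoro-3-formyl-4-methoxy-6-methylbenzoate F3, whose fluorine lies between a formyl and an ester group. F3 would be made from commercial 3-fluoro-5-methylanisole in three operations: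
- lithiation between fluorine and methoxy (n-BuLi, THF, −78 °C; DMF) to 2-fluoro-6-methoxy-4-methylbenzaldehyde F1;
- bromination para to the methoxy group (NBS, MeCN) to 3-bromo-2-fluoro-6-methoxy-4-methylbenzaldehyde F2;
- benzyloxycarbonylation (Pd(OAc)2, Xantphos, CO, BnOH, Et3N, toluene, 90 °C) to F3.

**Step 7.** The risk is consumption of the product as it forms: the ynoate is a Michael acceptor for the chromanone enolate and for any nucleophilic base, and elimination may also stop short. The fallback leaves the elimination route for direct substitution at the sp carbon. It sets out from phenol 7 and comes back at 11. Benzyl 3-bromopropiolate F4 (from benzyl propiolate, NBS and catalytic AgNO3 in acetone) would be kept in excess in MeCN at −20 °C while the caesium phenoxide of 7 is added slowly. Addition at the bromine-bearing carbon and loss of bromide from the resulting vinyl anion would give 11 under carbonate conditions only.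

**Step 2.** The risk is acylation at the position between the two oxygens, giving the isomeric chromanone, together with esterification of the hindered hydroxyl. The fallback changes the basis of regiocontrol from arene nucleophilicity to quinone electrophilicity. It sets out from quinone 2, isolated instead of reduced, and comes back at 5. Irradiation of 2 with 3-methylbut-2-enal in benzene (photochemical acylation of a quinone by an aldehyde) should place the acyl group on the ring carbon β to the more ketone-like carbonyl, the one beside the methyl-bearing carbon. This gives 1-(3,6-dihydroxy-4-methoxy-2-methylphenyl)-3-methylbut-2-en-1-one F5, which closes to 5 by oxa-Michael addition (K2CO3, MeOH).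

**Step 10.** The risk is hydrodebromination, or no turnover at all, because CO insertion and oxidative addition are both slowed at a carbon flanked by two oxygen substituents. The fallback builds the aldehyde carbon by cross-coupling and unmasks it oxidatively. It sets out from bromide 15 and comes back at 16. Suzuki–Miyaura coupling with potassium vinyltrifluoroborate (Pd(OAc)2, SPhos, Cs2CO3, THF/H2O, 80 °C) would give benzyl 3-ethenyl-2-[(6-isopropoxy-2,2,5-trimethyl-4-oxochroman-7-yl)oxy]-4-methoxy-6-methylbenzoate F6. Lemieux–Johnson cleavage (OsO4 cat., NaIO4, 2,6-lutidine, dioxane/H2O) would then give 16.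

**Step 12.** The risk is intermolecular esterification through the ring A hydroxyl, or rearrangement of the hindered O-acylisourea to an N-acylurea, before the seven-membered ring closes. The fallback closes ring C before a ring A phenol exists. It sets out from bromide 15 and comes back at target 18.
- BCl3 at −78 to 0 °C removes only the isopropyl and benzyl groups of 15, because without an ortho carbonyl the methyl ether is not activated. This gives 3-bromo-2-[(6-hydroxy-2,2,5-trimethyl-4-oxochroman-7-yl)oxy]-4-methoxy-6-methylbenzoic acid F7.
- DCC closure gives the bromo depsidone methyl ether F8.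
- The carbonylation conditions of step 10 give mollicellin B methyl ether F9.
- BCl3 at rt, now directed by the formyl group, removes the last methyl group to give 18.

## Further compounds

F1 | step 9 | 2-fluoro-6-methoxy-4-methylbenzaldehyde | O=Cc1c(F)cc(C)cc1OC
F2 | step 9 | 3-bromo-2-fluoro-6-methoxy-4-methylbenzaldehyde | O=Cc1c(F)c(Br)c(C)cc1OC
F3 | step 9 | benzyl 2-fluoro-3-formyl-4-methoxy-6-methylbenzoate | O=Cc1c(F)c(C(=O)OCc2ccccc2)c(C)cc1OC
F4 | step 7 | benzyl 3-bromopropiolate | O=C(OCc1ccccc1)C#CBr
F5 | step 2 | 1-(3,6-dihydroxy-4-methoxy-2-methylphenyl)-3-methylbut-2-en-1-one | CC(C)=CC(=O)c1c(C)c(O)c(OC)cc1O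
F6 | step 10 | benzyl 3-ethenyl-2-[(6-isopropoxy-2,2,5-trimethyl-4-oxochroman-7-yl)oxy]-4-methoxy-6-methylbenzoate | C=Cc1c(OC)cc(C)c(C(=O)OCc2ccccc2)c1Oc1cc2OC(C)(C)CC(=O)c2c(C)c1OC(C)C
F7 | step 12 | 3-bromo-2-[(6-hydroxy-2,2,5-trimethyl-4-oxochroman-7-yl)oxy]-4-methoxy-6-methylbenzoic acid | O=C(O)c1c(C)cc(OC)c(Br)c1Oc1cc2OC(C)(C)CC(=O)c2c(C)c1O
F8 | step 12 | bromo depsidone methyl ether (18 with Br in place of CHO and OMe in place of OH) | Cc1cc(OC)c(Br)c2c1C(=O)Oc1c(cc3c(c1C)C(=O)CC(C)(C)O3)O2
F9 | step 12 | mollicellin B methyl ether | Cc1cc(OC)c(C=O)c2c1C(=O)Oc1c(cc3c(c1C)C(=O)CC(C)(C)O3)O2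
A1 | alternative 1 | 3-formyl-2-(3-hydroxy-5-methylphenoxy)-4-methoxy-6-methylbenzoic acid | Cc1cc(OC)c(C=O)c(Oc2cc(O)cc(C)c2)c1C(=O)O
A2 | alternative 1 | tricyclic depsidone with a free ring B phenol | Cc1cc(OC)c(C=O)c2c1C(=O)Oc1c(C)cc(O)cc1O2
A3 | alternative 2 | tert-butyl 3-(1,3-dioxolan-2-yl)-2-{[4-hydroxy-3-oxo-4-(prop-1-en-2-yl)cyclobut-1-en-1-yl]oxy}-4-methoxy-6-methylbenzoate (racemic) | CC(=C)C1(O)C(=O)C=C1Oc1c(C2OCCO2)c(OC)cc(C)c1C(=O)OC(C)(C)C
A4 | alternative 2 | tert-butyl 2-(2,5-dihydroxy-3-methylphenoxy)-3-(1,3-dioxolan-2-yl)-4-methoxy-6-methylbenzoate | CC(C)(C)OC(=O)c1c(C)cc(OC)c(C2OCCO2)c1Oc1cc(O)cc(C)c1O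
A5 | alternative 3 | 7-{[3-(tert-butyldimethylsilyloxy)prop-1-yn-1-yl]oxy}-2,2,5-trimethyl-4-oxochroman-6-yl 2-diazo-4-methyl-3-oxopent-4-enoate | CC(=C)C(=O)C(=[N+]=[N-])C(=O)Oc1c(C)c2C(=O)CC(C)(C)Oc2cc1OC#CCO[Si](C)(C)C(C)(C)C
A6 | alternative 3 | mollicellin B with the formyl group as a tert-butyldimethylsilyloxymethyl group | Cc1cc(O)c(CO[Si](C)(C)C(C)(C)C)c2c1C(=O)Oc1c(cc3c(c1C)C(=O)CC(C)(C)O3)O2
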